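(The runs were generated by integration for an exercise; noise was put on by code.)

Count in equivalents of substrate, and a flask can be balanced by subtraction.

| flask | substrate | partner | second catalyst | precatalyst | temperature | remark | time |
|---|---|---|---|---|---|---|---|
| ochre | 0.050 M | 0.70 equiv | 0.1 mol% | 0.13 mol% | −5 °C | run made earlier |  |
| teal | 0.050 M | 0.70 equiv | 0.1 mol% | 0.3 mol% | 8 °C | run made earlier |  |
| amber | 0.050 M | 0.70 equiv | 0.15 mol% | 0.2 mol% | −5 °C | run made earlier |  |
| birch | 0.050 M | 0.700 equiv | 0.1 mol% | 0.2 mol% | 0 °C |  | 8.0 h |
| larch | 0.050 M | 0.700 equiv | 0.1 mol% | 0.2 mol% | 15 °C |  | 8.0 h |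
| cedar | 0.050 M | 0.700 equiv | 0.1 mol% | 0.2 mol% |  | at 15 °C until 4.0 h, from then on at 0 °C | 8.0 h |

| run | time / h | product / % | substrate / % |
|---|---|---|---|
| ochre | 0.417 | 3.7 | 86.0 |
| ochre | 1.33 | 29.2 | 40.9 |
| ochre | 2.50 | 59.6 | 11.1 |
| ochre | 3.00 | 64.6 | 6.1 |
| ochre | 5.00 | 68.9 | 1.2 |
| ochre | 6.00 | 69.5 | 1.3 |
| ochre | 8.00 | 69.1 | 1.0 |
| teal | 0.667 | 46.7 | 7.8 |
| teal | 1.00 | 59.2 | 0.8 |
| teal | 1.33 | 65.9 | 2.1 |
| teal | 2.50 | 70.4 | 0 |
| teal | 3.00 | 71.0 | 0 |
| teal | 5.00 | 70.3 | 2.7 |
| teal | 8.00 | 67.9 | 0 |
| amber | 0.667 | 14.7 | 61.8 |
| amber | 2.00 | 63.1 | 9.2 |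
| amber | 4.00 | 68.8 | 1.0 |
| amber | 6.00 | 70.0 | 0.5 |
| amber | 8.00 | 71.3 | 0 |

(standard deviation of a reading: 1 percentage point)

- the flask with the highest amount of product, in percent of the substrate charged ("all alike" if they lie within 1.5 percentage points) (birch / larch / cedar / all alike)
- final product, as a percentage of the substrate charged, in birch
- final product, as a percentage of the substrate charged, in larch
- final product, as a percentage of the substrate charged, in cedar

- the numbers in the tables scatter by 1 percentage point (one standard deviation)
- steps that have been proposed: substrate + free catalyst -> free catalyst + open intermediate; partner + precatalyst -> free catalyst + spent reagent; second catalyst + open intermediate <-> catalyst intermediate; partner + catalyst intermediate -> second catalyst + product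

Which reagent is charged in the smaller amount? It is the partner, at 0.700 equiv against one equivalent of substrate, so it is the limiting reagent. Each product takes one partner, each free catalyst made from precatalyst takes one more, and no proposed step returns any. You therefore reckon 69.8%: the partner budget, partner charged less precatalyst charged, read as percent of the substrate, which counts the charged precatalyst as activated. Birch, larch and cedar carry the same charges.

Is the budget used within 8.0 h? Ochre, with 0.13 mol% of precatalyst at −5 °C, reads 68.9% product at 5.00 h, which is 0.625 of that time. Birch is warmer and holds more precatalyst. Teal, at 8 °C, reads 70.4% at 2.50 h, and larch and cedar start warmer still, though with less precatalyst.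

Does anything then remove product? Teal's budget is 69.7%, and its last reading lies 1.8 percentage points below that, with a scatter of 1 point. Its last four readings average 69.9%, so you read no loss beyond the scatter, and you commit to 69.8% in each flask: alike within 1.5 points.

The forecast gives 69.8% in birch, as you do, but 63% in larch and 66.5% in cedar, with birch highest, on what it calls weak evidence for “a slow, temperature-sensitive product loss not among the proposed steps”.

The flasks give 69.8% in birch, 69.8% in larch and 69.8% in cedar: all alike.

    substrate + free catalyst → free catalyst + open intermediate (k = 380 M⁻¹ min⁻¹, Ea = 39.0 kJ mol⁻¹)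
    partner + precatalyst → free catalyst + spent reagent (k = 1.40 M⁻¹ min⁻¹, Ea = 41.0 kJ mol⁻¹)
    second catalyst + open intermediate ⇌ catalyst intermediate (K = 37.0 M⁻¹, k = 880 M⁻¹ min⁻¹, Ea = 46.0 kJ mol⁻¹, ΔH = −35.0 kJ mol⁻¹)
    partner + catalyst intermediate → second catalyst + product (k = 2100 M⁻¹ min⁻¹, Ea = 40.0 kJ mol⁻¹)
    (constants at 0 °C)

In larch, partner stands at 0% of its charge after 4.00 h, and a run ten times as long changes nothing. In larch the budget also leaves 30.2% of the substrate without partner, and that flask holds 30.2% as open intermediate, with 20.0% of the second catalyst as catalyst intermediate.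

Take birch with 0.280 equiv of partner: the budget becomes 27.8%. That neighbour flask gives 27.9% product, with 72.1% as open intermediate and 34.0% of the precatalyst still there.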